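## Retrosynthetic overview

1. The target is disconnected last at the fused butenolide: a silver-catalysed ring expansion of cyclopropenone 21 inserts the tethered N-formyl C=O into the three-membered ring. This forms the C5–C6 bond, the butenolide and the azepine in one step.
2. 21 comes from alkyne 19 (difluorocarbene addition, then hydrolysis). The C11 methyl of 19 comes from conjugate reduction and enolate methylation of butenolide 17.
3. 17 comes from acid 15 and silyloxyfuran 8 by a decarboxylative N-formyliminium vinylogous Mannich reaction (C9–C9a bond).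
4. 15 comes from benzyl N-formyl-L-prolinate 12 and silyloxyfuran 2 (Shono oxidation, vinylogous Mannich reaction for C3–C14, hydrogenation). L-Proline relays the chirality.
5. Ring order: pyrrolidine (chiral pool), then pendant lactone, then spiro lactone, then cyclopropenone, then fused butenolide and azepine together.

Assumption: atom labels follow croomine numbering (pyrrolidine C1–C3, N4, N,O-acetal C5, C6–C8, spiro C9, C9a; spiro lactone C10–C12 with 11-Me; pendant lactone C14–C17 with 16-Me); read this way the target SMILES is 3S,5S,9S,9aS,11R,14S,16S, and 5-iodopent-2-yne is made rather than bought.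

## Route

Step 1
Reactants: 1 3-methylfuran-2(5H)-one
Product: 2 3-methyl-2-(triisopropylsilyloxy)furan
Conditions: TIPSOTf, Et3N, CH2Cl2, 0 °C to rt
Reagents that add atoms: triisopropylsilyl triflate, CC(C)[Si](C(C)C)(C(C)C)OS(=O)(=O)C(F)(F)F
Why: Soft enolisation and O-silylation of the butenolide gives the aromatic 2-silyloxyfuran, the standard dienolate equivalent for vinylogous Mannich reactions; no stereocentre is involved.

Step 2
Reactants: 3 furan-2(5H)-one
Product: 4 2-(triisopropylsilyloxy)furan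
Conditions: TIPSOTf, Et3N, CH2Cl2, 0 °C to rt
Reagents that add atoms: triisopropylsilyl triflate, CC(C)[Si](C(C)C)(C(C)C)OS(=O)(=O)C(F)(F)F
Why: Same soft enolisation and O-silylation as in step 1; the bulky silyl group is chosen because it survives the later ring lithiation.

Step 3
Reactants: 5 pent-3-yn-1-ol
Product: 6 5-iodopent-2-yne
Conditions: I2, PPh3, imidazole, CH2Cl2, 0 °C to rt
Reagents that add atoms: iodine, II
Why: Appel iodination of a primary alcohol (SN2 on the alkoxyphosphonium ion) gives the alkylating agent without touching the internal alkyne.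

Step 4
Reactants: 4 2-(triisopropylsilyloxy)furan; 6 5-iodopent-2-yne
Product: 8 5-(pent-3-yn-1-yl)-2-(triisopropylsilyloxy)furan, via 5-lithiofuran 7 (not isolated)
Conditions: s-BuLi, TMEDA, THF, 0 °C; then 6, −78 °C to rt
Reagents that add atoms: none
Why: Ring lithiation at C5 (the C–H next to the ring oxygen) followed by SN2 alkylation with the primary iodide installs the C8–C7 chain carrying the future cyclopropenone carbons.

Step 5
Reactants: 9 L-proline; 10 ethyl formate
Product: 12 benzyl (2S)-1-formylpyrrolidine-2-carboxylate, via benzyl L-prolinate hydrochloride 11 (not isolated)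
Conditions: BnOH, SOCl2, 0 °C to rt, concentrate; then 10 (as solvent), Et3N, reflux
Reagents that add atoms: benzyl alcohol, OCc1ccccc1
Why: Thionyl chloride esterification followed by N-formylation through aminolysis of ethyl formate leaves the chiral-pool (S) centre untouched; the formyl group is both the N-acyl activator and the future C5–O unit.

Step 6
Reactants: 12 benzyl (2S)-1-formylpyrrolidine-2-carboxylate
Product: 13 benzyl (2S)-1-formyl-5-methoxypyrrolidine-2-carboxylate (C5 epimer mixture)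
Conditions: graphite anode, Pt cathode, Et4NOTs, MeOH, 0 °C, 2.5 F/mol, undivided cell
Reagents that add atoms: methanol, CO
Why: Shono anodic α-methoxylation occurs at the ring CH2 next to nitrogen and not at the ester-deactivated C2–H; the new N,O-acetal centre is lost again on ionisation, so its configuration does not matter.

Step 7
Reactants: 13 benzyl (2S)-1-formyl-5-methoxypyrrolidine-2-carboxylate; 2 3-methyl-2-(triisopropylsilyloxy)furan
Product: 14 benzyl (2S,5S)-1-formyl-5-[(2S)-4-methyl-5-oxo-2,5-dihydrofuran-2-yl]pyrrolidine-2-carboxylate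
Conditions: TIPSOTf (10 mol%), CH2Cl2, −78 °C
Reagents that add atoms: none
Why: Vinylogous Mannich reaction of the N-formyliminium ion with the furan C5: attack occurs trans to the ester (held pseudo-axial by A(1,3) strain with the N-acyl group) and with the usual threo preference of silyloxyfuran additions, setting C3 (S) and C14 (S).

Step 8
Reactants: 14 benzyl (2S,5S)-1-formyl-5-[(2S)-4-methyl-5-oxo-2,5-dihydrofuran-2-yl]pyrrolidine-2-carboxylate
Product: 15 (2S,5S)-1-formyl-5-[(2S,4S)-4-methyl-5-oxooxolan-2-yl]pyrrolidine-2-carboxylic acid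
Conditions: H2 (1 atm), 10% Pd/C, EtOAc–MeOH, rt
Reagents that add atoms: none
Why: Heterogeneous hydrogenation adds H2 to the butenolide face opposite the pyrrolidinyl group, giving the cis α,γ-disubstituted lactone (C16 S), and the same operation hydrogenolyses the benzyl ester.

Step 9
Reactants: 15 (2S,5S)-1-formyl-5-[(2S,4S)-4-methyl-5-oxooxolan-2-yl]pyrrolidine-2-carboxylic acid; 8 5-(pent-3-yn-1-yl)-2-(triisopropylsilyloxy)furan
Product: 17 (2S,5S)-2-[(2S)-5-oxo-2-(pent-3-yn-1-yl)-2,5-dihydrofuran-2-yl]-5-[(2S,4S)-4-methyl-5-oxooxolan-2-yl]pyrrolidine-1-carbaldehyde, via 2-acetoxypyrrolidine 16 (not isolated)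
Conditions: PhI(OAc)2, I2, CH2Cl2, visible light, rt; aq. Na2S2O3 wash, concentrate; then 8, TIPSOTf (20 mol%), CH2Cl2, −78 °C
Reagents that add atoms: none
Why: Radical decarboxylation–oxidation (Suárez type) converts the carboxyl group into an N-acyliminium precursor, and the vinylogous Mannich reaction of the 5-substituted silyloxyfuran at its γ-carbon then occurs trans to the C3 lactone substituent with the same threo sense, setting C9a (S) and the quaternary C9 (S).

Step 10
Reactants: 17 (2S,5S)-2-[(2S)-5-oxo-2-(pent-3-yn-1-yl)-2,5-dihydrofuran-2-yl]-5-[(2S,4S)-4-methyl-5-oxooxolan-2-yl]pyrrolidine-1-carbaldehyde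
Product: 19 (2S,5S)-2-[(2S,4R)-4-methyl-5-oxo-2-(pent-3-yn-1-yl)oxolan-2-yl]-5-[(2S,4S)-4-methyl-5-oxooxolan-2-yl]pyrrolidine-1-carbaldehyde, via lithium enolate 18 (not isolated)
Conditions: LiBH(s-Bu)3, THF, −78 °C; then MeI, DMPU, −78 to −40 °C
Reagents that add atoms: iodomethane, CI
Why: Reductive alkylation: 1,4-hydride addition to the butenolide (alkyne, saturated lactone and formamide are inert at −78 °C) gives the lactone enolate, which is methylated on the face of the primary chain, opposite the bulkier N-formylpyrrolidinyl group, setting C11 (R).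

Step 11
Reactants: 19 (2S,5S)-2-[(2S,4R)-4-methyl-5-oxo-2-(pent-3-yn-1-yl)oxolan-2-yl]-5-[(2S,4S)-4-methyl-5-oxooxolan-2-yl]pyrrolidine-1-carbaldehyde
Product: 21 (2S,5S)-2-[(2S,4R)-4-methyl-2-[2-(2-methyl-3-oxocycloprop-1-en-1-yl)ethyl]-5-oxooxolan-2-yl]-5-[(2S,4S)-4-methyl-5-oxooxolan-2-yl]pyrrolidine-1-carbaldehyde, via gem-difluorocyclopropene 20 (not isolated)
Conditions: TMSCF2Br, n-Bu4NBr (cat.), toluene, 110 °C; then wet SiO2, CH2Cl2, rt
Reagents that add atoms: (bromodifluoromethyl)trimethylsilane, C[Si](C)(C)C(F)(F)Br; water, O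
Why: Difluorocarbene addition to the electron-rich dialkyl alkyne followed by hydrolysis of the CF2 group is the standard cyclopropenone synthesis; the electron-poor carbonyl groups do not react with the electrophilic carbene and no stereocentre is touched.

Step 12
Reactants: 21 (2S,5S)-2-[(2S,4R)-4-methyl-2-[2-(2-methyl-3-oxocycloprop-1-en-1-yl)ethyl]-5-oxooxolan-2-yl]-5-[(2S,4S)-4-methyl-5-oxooxolan-2-yl]pyrrolidine-1-carbaldehyde
Product: 22 target CNP0155196.1 (3S,5S,9S,9aS,11R,14S,16S)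
Conditions: AgOTf (10 mol%), 4 Å MS, ClCH2CH2Cl, 60 °C
Reagents that add atoms: none
Why: Proposed new method: monovalent silver activates the cyclopropenone as a hydroxycyclopropenylium-type species, the formamide oxygen adds to its carbonyl carbon, and strain-driven C–C cleavage gives a vinylsilver/O-acyl formiminium pair that closes by C–C bond formation, so the three-membered ring is expanded stepwise (not pericyclic) to the 5-aminobutenolide while the tether closes the azepine (only the tether-bearing alkene carbon can reach the iminium carbon without forming a bridged eight-membered ring), and the epimerisable N,O-acetal C5 is expected to settle through the ring-opened iminium carboxylate to the S epimer with C5–O on the face of H-9a, away from the pyrrolidine C1; the closest known reaction type is the intermolecular silver- or phosphine-promoted formal (3+2) ring expansion of diarylcyclopropenones with formamides or aldehydes to butenolides, not shown for dialkylcyclopropenones, tethered formamides or ring closure.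

## Compound list

1 | 3-methylfuran-2(5H)-one | CC1=CCOC1=O | starting material
2 | 3-methyl-2-(triisopropylsilyloxy)furan | Cc1ccoc1O[Si](C(C)C)(C(C)C)C(C)C | intermediate
3 | furan-2(5H)-one | O=C1OCC=C1 | starting material
4 | 2-(triisopropylsilyloxy)furan | CC(C)[Si](Oc1ccco1)(C(C)C)C(C)C | intermediate
5 | pent-3-yn-1-ol | CC#CCCO | starting material
6 | 5-iodopent-2-yne | CC#CCCI | intermediate
7 | 5-lithio-2-(triisopropylsilyloxy)furan | [Li]c1ccc(O[Si](C(C)C)(C(C)C)C(C)C)o1 | intermediate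
8 | 5-(pent-3-yn-1-yl)-2-(triisopropylsilyloxy)furan | CC#CCCc1ccc(O[Si](C(C)C)(C(C)C)C(C)C)o1 | intermediate
9 | L-proline | OC(=O)[C@@H]1CCCN1 | starting material
10 | ethyl formate | CCOC=O | starting material
11 | benzyl L-prolinate hydrochloride | [Cl-].O=C(OCc1ccccc1)[C@@H]1CCC[NH2+]1 | intermediate
12 | benzyl (2S)-1-formylpyrrolidine-2-carboxylate | O=CN1CCC[C@H]1C(=O)OCc1ccccc1 | intermediate
13 | benzyl (2S)-1-formyl-5-methoxypyrrolidine-2-carboxylate (C5 epimer mixture) | COC1CC[C@@H](C(=O)OCc2ccccc2)N1C=O | intermediate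
14 | benzyl (2S,5S)-1-formyl-5-[(2S)-4-methyl-5-oxo-2,5-dihydrofuran-2-yl]pyrrolidine-2-carboxylate | O=C(OCc1ccccc1)[C@@H]1CC[C@@H]([C@@H]2C=C(C)C(=O)O2)N1C=O | intermediate
15 | (2S,5S)-1-formyl-5-[(2S,4S)-4-methyl-5-oxooxolan-2-yl]pyrrolidine-2-carboxylic acid | OC(=O)[C@@H]1CC[C@@H]([C@@H]2C[C@H](C)C(=O)O2)N1C=O | intermediate
16 | (5S)-1-formyl-5-[(2S,4S)-4-methyl-5-oxooxolan-2-yl]pyrrolidin-2-yl acetate (C2 epimer mixture) | CC(=O)OC1CC[C@@H]([C@@H]2C[C@H](C)C(=O)O2)N1C=O | intermediate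
17 | (2S,5S)-2-[(2S)-5-oxo-2-(pent-3-yn-1-yl)-2,5-dihydrofuran-2-yl]-5-[(2S,4S)-4-methyl-5-oxooxolan-2-yl]pyrrolidine-1-carbaldehyde | CC#CCC[C@]1(C=CC(=O)O1)[C@@H]2CC[C@@H]([C@@H]3C[C@H](C)C(=O)O3)N2C=O | intermediate
18 | lithium enolate of the 1,4-reduced lactone of 17 (lithium 4,5-dihydrofuran-2-olate, same configuration as 17) | CC#CCC[C@]1(CC=C(O[Li])O1)[C@@H]2CC[C@@H]([C@@H]3C[C@H](C)C(=O)O3)N2C=O | intermediate
19 | (2S,5S)-2-[(2S,4R)-4-methyl-5-oxo-2-(pent-3-yn-1-yl)oxolan-2-yl]-5-[(2S,4S)-4-methyl-5-oxooxolan-2-yl]pyrrolidine-1-carbaldehyde | CC#CCC[C@]1(C[C@@H](C)C(=O)O1)[C@@H]2CC[C@@H]([C@@H]3C[C@H](C)C(=O)O3)N2C=O | intermediate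
20 | (2S,5S)-2-[(2S,4R)-2-[2-(3,3-difluoro-2-methylcycloprop-1-en-1-yl)ethyl]-4-methyl-5-oxooxolan-2-yl]-5-[(2S,4S)-4-methyl-5-oxooxolan-2-yl]pyrrolidine-1-carbaldehyde | CC1=C(CC[C@]2(C[C@@H](C)C(=O)O2)[C@@H]3CC[C@@H]([C@@H]4C[C@H](C)C(=O)O4)N3C=O)C1(F)F | intermediate
21 | (2S,5S)-2-[(2S,4R)-4-methyl-2-[2-(2-methyl-3-oxocycloprop-1-en-1-yl)ethyl]-5-oxooxolan-2-yl]-5-[(2S,4S)-4-methyl-5-oxooxolan-2-yl]pyrrolidine-1-carbaldehyde | CC1=C(CC[C@]2(C[C@@H](C)C(=O)O2)[C@@H]3CC[C@@H]([C@@H]4C[C@H](C)C(=O)O4)N3C=O)C1=O | intermediate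
22 | CNP0155196.1: (3S,5S,9S,9aS,11R,14S,16S) pyrrolo[1,2-a]azepine with a C9 spiro α-methyl-γ-lactone, a C3 (2S,4S)-4-methyl-5-oxooxolan-2-yl group and a C5–C6 fused α-methylbutenolide whose ring oxygen sits on C5 | CC1=C2CC[C@]3(C[C@@H](C)C(=O)O3)[C@@H]3CC[C@@H]([C@@H]4C[C@H](C)C(=O)O4)N3[C@H]2OC1=O | target

## Step count and risks

Total steps: 12. Longest linear sequence: 8 (steps 5 to 12, from L-proline).

Steps most likely to fail:

Step 12 (the proposed silver-catalysed ring expansion). Risks are hydrolytic opening of the cyclopropenone, no turnover with a dialkylcyclopropenone, and a mixture of C5 epimers. The fallback uses known chemistry, sets out from 15 (with in-flask 7) and comes back at 22. Lithiofuran 7 is alkylated with 5-bromopent-1-ene to give 5-(pent-4-en-1-yl)-2-(triisopropylsilyloxy)furan F1. Acid 15 is decarboxylated to 16 and coupled with F1 as in step 9 to give (2S,5S)-2-[(2S)-5-oxo-2-(pent-4-en-1-yl)-2,5-dihydrofuran-2-yl]-5-[(2S,4S)-4-methyl-5-oxooxolan-2-yl]pyrrolidine-1-carbaldehyde F2. LiBH(s-Bu)3 and then MeI, through the lithium enolate F3 (not isolated), give (2S,5S)-2-[(2S,4R)-4-methyl-5-oxo-2-(pent-4-en-1-yl)oxolan-2-yl]-5-[(2S,4S)-4-methyl-5-oxooxolan-2-yl]pyrrolidine-1-carbaldehyde F4. Ozonolysis (O3, CH2Cl2–MeOH, −78 °C; Me2S) gives 4-[(2S,4R)-2-[(2S,5S)-1-formyl-5-[(2S,4S)-4-methyl-5-oxooxolan-2-yl]pyrrolidin-2-yl]-4-methyl-5-oxooxolan-2-yl]butanal F5. HCl in MeOH removes the N-formyl group and masks the aldehyde, giving (3R,5S)-5-(4,4-dimethoxybutyl)-3-methyl-5-[(2S,5S)-5-[(2S,4S)-4-methyl-5-oxooxolan-2-yl]pyrrolidin-2-yl]oxolan-2-one hydrochloride F6. Warming F6 with pyruvic acid and NaOAc in aqueous AcOH frees the amino aldehyde, which closes to the seven-membered cyclic enamine. This then undergoes the secondary-amine/enolisable-aldehyde/α-oxo-acid condensation (aldol at C6, dehydration, lactonisation of the carboxylate onto the iminium carbon C5) to give 22. This condensation is the pyruvic acid counterpart of the well-used glyoxylic acid–morpholine route to 5-aminobutenolides.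

Step 10 (reductive methylation). Risks are 1,2-reduction, proton transfer from the pendant lactone, and modest facial selectivity at C11. The fallback sets out from 15, 2 and 6 and comes back at 22; it carries the methyl group in from the furan and sets C11 last. Lithiation of 2 (s-BuLi, TMEDA) gives 5-lithio-3-methyl-2-(triisopropylsilyloxy)furan F7 (not isolated), which is alkylated with 6 to 3-methyl-5-(pent-3-yn-1-yl)-2-(triisopropylsilyloxy)furan F8. Coupling with 15 through 16 as in step 9 gives (2S,5S)-2-[(2S)-4-methyl-5-oxo-2-(pent-3-yn-1-yl)-2,5-dihydrofuran-2-yl]-5-[(2S,4S)-4-methyl-5-oxooxolan-2-yl]pyrrolidine-1-carbaldehyde F9. TMSCF2Br with n-Bu4NBr and then wet silica, through the gem-difluorocyclopropene F10 (not isolated), give the cyclopropenone F11. The AgOTf ring expansion of step 12 gives the 10,11-didehydro tricycle F12. Hydrogenation over Rh/C then reduces only the trisubstituted spiro butenolide, with hydrogen delivered from the face anchored by the amine nitrogen, to give 22. The tetrasubstituted fused butenolide and the N,O-acetal are left alone by rhodium.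

Step 9 (decarboxylative vinylogous Mannich reaction forming the quaternary C9). Risks are α- versus γ-attack of the furan and a low trans/threo ratio. The fallback sets out from 15 and 6 and comes back at 19; it builds the spiro lactone on a ketone instead. Acid 15 is converted (EtSH, EDC·HCl, DMAP) into S-ethyl (2S,5S)-1-formyl-5-[(2S,4S)-4-methyl-5-oxooxolan-2-yl]pyrrolidine-2-carbothioate F13. Iodide 6 and zinc dust give iodo(pent-3-yn-1-yl)zinc F14, which is coupled with F13 under PdCl2(PPh3)2 catalysis (Fukuyama ketone synthesis) to (2S,5S)-2-(hex-4-ynoyl)-5-[(2S,4S)-4-methyl-5-oxooxolan-2-yl]pyrrolidine-1-carbaldehyde F15. SmI2-mediated ketyl–olefin coupling with methyl methacrylate (t-BuOH, THF, −78 °C) then gives 19 directly after lactonisation. The C9 configuration relies on chelation of the samarium ketyl by the formamide oxygen, and the C9/C11 diastereomers are separated by chromatography.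

Further compounds

F1 | step 12 | 5-(pent-4-en-1-yl)-2-(triisopropylsilyloxy)furan | C=CCCCc1ccc(O[Si](C(C)C)(C(C)C)C(C)C)o1
F2 | step 12 | (2S,5S)-2-[(2S)-5-oxo-2-(pent-4-en-1-yl)-2,5-dihydrofuran-2-yl]-5-[(2S,4S)-4-methyl-5-oxooxolan-2-yl]pyrrolidine-1-carbaldehyde | C=CCCC[C@]1(C=CC(=O)O1)[C@@H]2CC[C@@H]([C@@H]3C[C@H](C)C(=O)O3)N2C=O
F3 | step 12 | lithium enolate of the 1,4-reduced lactone of F2 | C=CCCC[C@]1(CC=C(O[Li])O1)[C@@H]2CC[C@@H]([C@@H]3C[C@H](C)C(=O)O3)N2C=O
F4 | step 12 | (2S,5S)-2-[(2S,4R)-4-methyl-5-oxo-2-(pent-4-en-1-yl)oxolan-2-yl]-5-[(2S,4S)-4-methyl-5-oxooxolan-2-yl]pyrrolidine-1-carbaldehyde | C=CCCC[C@]1(C[C@@H](C)C(=O)O1)[C@@H]2CC[C@@H]([C@@H]3C[C@H](C)C(=O)O3)N2C=O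
F5 | step 12 | 4-[(2S,4R)-2-[(2S,5S)-1-formyl-5-[(2S,4S)-4-methyl-5-oxooxolan-2-yl]pyrrolidin-2-yl]-4-methyl-5-oxooxolan-2-yl]butanal | O=CCCC[C@]1(C[C@@H](C)C(=O)O1)[C@@H]2CC[C@@H]([C@@H]3C[C@H](C)C(=O)O3)N2C=O
F6 | step 12 | (3R,5S)-5-(4,4-dimethoxybutyl)-3-methyl-5-[(2S,5S)-5-[(2S,4S)-4-methyl-5-oxooxolan-2-yl]pyrrolidin-2-yl]oxolan-2-one hydrochloride | [Cl-].COC(OC)CCC[C@]1(C[C@@H](C)C(=O)O1)[C@@H]2CC[C@@H]([C@@H]3C[C@H](C)C(=O)O3)[NH2+]2
F7 | step 10 | 5-lithio-3-methyl-2-(triisopropylsilyloxy)furan | [Li]c1cc(C)c(O[Si](C(C)C)(C(C)C)C(C)C)o1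
F8 | step 10 | 3-methyl-5-(pent-3-yn-1-yl)-2-(triisopropylsilyloxy)furan | CC#CCCc1cc(C)c(O[Si](C(C)C)(C(C)C)C(C)C)o1
F9 | step 10 | (2S,5S)-2-[(2S)-4-methyl-5-oxo-2-(pent-3-yn-1-yl)-2,5-dihydrofuran-2-yl]-5-[(2S,4S)-4-methyl-5-oxooxolan-2-yl]pyrrolidine-1-carbaldehyde | CC#CCC[C@]1(C=C(C)C(=O)O1)[C@@H]2CC[C@@H]([C@@H]3C[C@H](C)C(=O)O3)N2C=O
F10 | step 10 | (2S,5S)-2-[(2S)-2-[2-(3,3-difluoro-2-methylcycloprop-1-en-1-yl)ethyl]-4-methyl-5-oxo-2,5-dihydrofuran-2-yl]-5-[(2S,4S)-4-methyl-5-oxooxolan-2-yl]pyrrolidine-1-carbaldehyde | CC1=C(CC[C@]2(C=C(C)C(=O)O2)[C@@H]3CC[C@@H]([C@@H]4C[C@H](C)C(=O)O4)N3C=O)C1(F)F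
F11 | step 10 | (2S,5S)-2-[(2S)-4-methyl-2-[2-(2-methyl-3-oxocycloprop-1-en-1-yl)ethyl]-5-oxo-2,5-dihydrofuran-2-yl]-5-[(2S,4S)-4-methyl-5-oxooxolan-2-yl]pyrrolidine-1-carbaldehyde | CC1=C(CC[C@]2(C=C(C)C(=O)O2)[C@@H]3CC[C@@H]([C@@H]4C[C@H](C)C(=O)O4)N3C=O)C1=O
F12 | step 10 | 10,11-didehydro analogue of 22 (spiro butenolide in place of the spiro lactone; 3S,5S,9S,9aS,14S,16S) | CC1=C2CC[C@]3(C=C(C)C(=O)O3)[C@@H]3CC[C@@H]([C@@H]4C[C@H](C)C(=O)O4)N3[C@H]2OC1=O
F13 | step 9 | S-ethyl (2S,5S)-1-formyl-5-[(2S,4S)-4-methyl-5-oxooxolan-2-yl]pyrrolidine-2-carbothioate | CCSC(=O)[C@@H]1CC[C@@H]([C@@H]2C[C@H](C)C(=O)O2)N1C=O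
F14 | step 9 | iodo(pent-3-yn-1-yl)zinc | CC#CCC[Zn]I
F15 | step 9 | (2S,5S)-2-(hex-4-ynoyl)-5-[(2S,4S)-4-methyl-5-oxooxolan-2-yl]pyrrolidine-1-carbaldehyde | CC#CCCC(=O)[C@@H]1CC[C@@H]([C@@H]2C[C@H](C)C(=O)O2)N1C=O
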